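## The problem

Target 28 is an 8,8a-dihydro-1H-isochromen-6(7H)-one (numbered C1, O2, C3, C4, C4a, C5 to C8, C8a) in which a cyclohexenone is fused through the C4a–C8a bond to a 2H-pyran, so that the enol ether O2–C3=C4, the C4a=C5 double bond and the C6 ketone form one push-pull dienone that carries chlorine on C5 and an (E,E)-dienyl chain on C3. The carbocycle holds three contiguous stereocentres, C7 (R, a tertiary carbinol bearing methyl), C8 (R) and C8a (S), with the 7-hydroxyl, the 8-hydroxyl and the C1 methylene all on one face, while the chain holds two further centres (C5' R, C6' S) that lie too far from the ring to be set from it and must arrive in a separate enantiopure fragment. C8 is the natural anchor among the ring centres: its oxygen can deliver C1 to C8a through a tether, and once it stands axial in a cis-fused bicycle it can steer a nucleophile onto a C7 ketone from the opposite face, which leaves the new 7-hydroxyl cis to it. The C6 ketone is both an α-ketol (C7) and a β-ketol (C8), so base invites α-ketol shift and retro-aldol cleavage, and H-8a, γ to the dienone and next to the 8-hydroxyl, can be lost under base or strong acid, which would epimerise C8a or expel O8. The enol ether and the polyene do not survive hot acid or strong electrophiles, and the chlorine must go to C5 of a polyene with several nucleophilic carbons, so the chromophore should be built last and under mild conditions. The feature that makes the key step possible is that C4 and the ring carbons C4a, C5, C6, C7, C8 and C8a, with oxygen on C6, C7 and C8, are the skeleton of shikimic acid 1, whose carboxyl is C4, whose enoate double bond is C4a=C8a and whose allylic carbinol is C8. Because O8 sits next to the β-carbon C8a of the enoate, a one-carbon radical tethered to O8 can reach C8a only through a five-membered ring, and only on the face of O8.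

## Retrosynthesis

**C5–Cl (28 to 27).** The chlorine is removed first. C5 is the α-carbon of a vinylogous ester and the most nucleophilic ring position, so an electrophilic chlorination of 27 is the shortest way to place it. Carrying a chloro-enone through coupling and ring closure would add steps. The forward reaction must prefer C5 over C4 and over the chain.

**O2–C3 (27 to 26).** The pyran is opened at the enol ether bond to give the hydroxy dienynone 26. This cut is preferred to a cut at C1–O2 because the C1 hydroxyl then adds to an alkyne that already holds the complete chain. The forward reaction must close 6-endo on C3 and not 5-exo on C4; the electron-rich dienyl group on C3 and the electron-poor C4a on C4 polarise the alkyne in the right sense for a π-acid.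

**C3–C1' (26, via its protected form 25, to 18 and 24).** Cutting between the alkyne and the diene gives the ring fragment 18 (a terminal ynenone) and the dienyl iodide 24. This is the most convergent cut: both chain stereocentres and both double bonds leave with 24, and the alkyne–vinyl iodide coupling keeps double-bond geometry.

**Side chain (24 to 23, 22, 21, 20 and 19).** The iodide 24 comes from enal 23 by one-carbon iodo-olefination. The enal comes from aldehyde 22 by a stabilised ylide olefination. Aldehyde 22 comes through silyl ether 21 from hydroxy ester 20, whose two stereocentres arise from ethyl (S)-3-hydroxybutanoate 19 by anti-selective dianion methylation. One purchased stereocentre thus controls the second.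

**C4a=C5 and C6=O (18 to 17, 16 and 15).** The enone 18 is taken back through ketone 17 to the saturated 6,7-diol 16 and its silyl ether 15. Because C7 is quaternary by then, the C6 ketone can enolise only towards C5, so dehydrogenation can give only the C4a=C5 double bond. This is why the methyl group is introduced before the C6 oxidation.

**C7–CH3 (15 to 14 and 13).** The tertiary carbinol 15 is cut to ketone 14 and a methyl nucleophile. Ketone 14 comes from the secondary alcohol 13, in which C1–OH and O8 are tied as an arylidene acetal. The acetal makes the 7-hydroxyl the only free one and gives a cis-fused bicycle with an axial C8–O bond that directs the addition.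

**C4≡C3 (13 to 12, 11 and 10).** The alkyne carbon C3 is removed by a one-carbon homologation of the lactol 11, which comes from the γ-lactone 10. The triol ester 9, a γ-hydroxy ester with C1–OH cis to the C4 ester, would lactonise in any case, so the plan uses lactone 10 as a joint mask for C1–OH and C4 and opens it directly to hydroxy alkyne 12.

**C1–C8a and C1–O2 (10 to 9, 8 and 7).** Lactone 10 is the oxidation product (through 9) of the cis-fused siloxane 8, and 8 comes from the (bromomethyl)silyl ether 7 by breaking the C1–C8a bond. This is the central cut. It turns the hardest relationship of the ring (C1 cis to O8 on C8a) into a consequence of ring size, and it reduces the carbocycle to an unmodified shikimate.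

**Tether and protecting groups (7 to 5, 4, 3, 2, then 1 and 6).** Ether 7 is the 3-O-silyl derivative of diol 5, made with chlorosilane 6. Diol 5 comes from shikimic acid 1 through methyl ester 2, acetonide 3 and silyl ether 4, which differentiate O5 (the future C6 oxygen) from the 3,4-diol.

## Roads not taken

Alternative 1: ring expansion with dichlorocarbene to bring in C5 together with its chlorine. The cut removes C5, breaking C5–C6 and C5–C4a, so the carbocycle shrinks to a five-membered ring, present as the silyl enol ether A1 fused to a δ-lactone. In the forward direction dichlorocarbene adds to the enol ether double bond of A1 and the resulting three-membered ring opens with loss of chloride to the 2-chloro-enone A2.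

- Merits: C5, its chlorine and the C4a=C5 double bond arrive in one operation and the chlorine position is unambiguous. In this respect the road is better than the chosen plan, which chlorinates a polyene in step 22 and needs a dehydrogenation in step 13.
- Weak points: A1 still carries C7, C8 and C8a, now on a cyclopentene with no evident chiral-pool source, so the stereochemical problem is moved and not solved. The carbene is generated under strongly basic conditions in the presence of a lactone with an acidic C4 methylene. After the expansion, the lactone carbonyl of A2 must still be turned into the dienyl enol ether next to a chloro-enone.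
- Comparison: the chosen plan offers a purchased carbocycle with C8 already set and a tether that fixes C8a, and pays for this with a less certain chlorination.

Alternative 2: enzymatic cis-dihydroxylation of an arene as the source of C7 and C8. The cut is at the two C–O bonds of C7 and C8 and leads back to benzoic acid A3. Whole cells expressing benzoate 1,2-dioxygenase add both atoms of dioxygen to one face of A3, at the carboxyl-bearing carbon and its neighbour, and give the diene diol acid A4; no ring is closed.

- Merits: one step from the very cheap A3 sets the quaternary C7 and C8 as a cis-diol in the absolute sense that 28 needs, with the carboxyl in the place of the C7 methyl. This is a more certain origin for C7 than the face-selective addition of step 11.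
- Weak points: the carboxyl of A4 must be reduced to methyl at a hindered tertiary centre. C1, C4 and the C6 oxygen are all missing. The diene of A4 must be desymmetrised so that a carbon goes to C8a cis to O8, another to C4a and an oxygen to C6, each with its own regio- and stereochemical question. A fermentation is also required.
- Comparison: shikimic acid 1 already contains C4 and the oxygens on C6, C7 and C8, and the tether answers the C8a question, at the price of one added methyl group.

Alternative 3: an acyclic ynone folded by Michael addition and cyclodehydration. The cut is at C4a–C5 and O2–C3. Cs2CO3 makes the chloromethyl ketone enolate of the acyclic ynone A5 add to the ynone carbon C4a and close the carbocycle; camphorsulfonic acid then condenses the C1 hydroxyl with the C3 ketone to give the protected target A6.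

- Merits: this is the most convergent road. Both rings form in one flask, the chain is already attached and the chlorine is built in, so there is no late halogenation and no dehydrogenation. In end-game step economy it is superior to the chosen plan.
- Weak points: A5 carries C7, C8 and C8a on an open chain, so a quaternary carbinol and two neighbours must be set by acyclic stereocontrol, in a sequence unlikely to be shorter than the shikimate one. H-8a of A5 is propargylic and becomes γ to two carbonyls, so carbonate can epimerise it. The chloromethyl ketone enolate and the free C1 hydroxyl of A5 have competing paths (displacement of chloride, oxa-Michael addition, epoxide formation).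
- Comparison: the chosen plan offers absolute configuration from the pool, a ring that exists from the first step and a C8/C8a relationship enforced by ring size.

Key step: step 5

Remark on naming: core intermediates use the isochromene numbering of 28; shikimate numbering appears only in the names of 1 to 7; TBS is tert-butyldimethylsilyl.

Assumption: C4a of 8 to 16 is drawn as the epimer expected from hydrogen transfer anti to C1; the centre is erased in step 13 and either epimer serves.

Assumption: lactol 11 is an anomeric mixture, and the acetal carbon of 13 to 18 and 25 is drawn with the aryl group equatorial, the thermodynamic arrangement.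

## Route

Step 1
Reactants: 1 shikimic acid
Product: 3 methyl 3,4-O-isopropylidene shikimate, via methyl shikimate 2 (not isolated)
Conditions: MeOH, CSA (cat.), reflux; evaporate; then 2,2-dimethoxypropane, acetone, rt
Reagents that add atoms: methanol, CO; 2,2-dimethoxypropane, COC(C)(C)OC
Why: Fischer esterification followed by thermodynamic ketalisation; the cis-3,4-diol closes the five-membered dioxolane in preference to the trans-4,5-diol, so only the 5-hydroxyl stays free.

Step 2
Reactants: 3 methyl 3,4-O-isopropylidene shikimate
Product: 4 methyl 5-O-TBS-3,4-O-isopropylidene shikimate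
Conditions: TBSCl, imidazole, DMF, rt
Reagents that add atoms: tert-butyldimethylsilyl chloride, CC(C)(C)[Si](C)(C)Cl
Why: Standard silylation of the single free secondary hydroxyl; the TBS ether on the future O6 is chosen to survive aqueous acid, tin radicals, fluoride-buffered peroxide, hydride and Grignard reagents until step 12.

Step 3
Reactants: 4 methyl 5-O-TBS-3,4-O-isopropylidene shikimate
Product: 5 methyl 5-O-TBS shikimate (free 3,4-cis-diol)
Conditions: AcOH/H2O (4:1), 40 °C
Reagents that add atoms: none
Why: Acid hydrolysis of a cis-fused dioxolane is much faster than cleavage of a secondary TBS ether in aqueous acetic acid, so the acetonide is removed selectively.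

Step 4
Reactants: 5 methyl 5-O-TBS shikimate; 6 (bromomethyl)chlorodimethylsilane
Product: 7 methyl 3-O-[(bromomethyl)dimethylsilyl]-5-O-TBS shikimate (4-hydroxyl free)
Conditions: Et3N, DMAP (cat.), CH2Cl2, −40 → 0 °C; filtered and used crude
Reagents that add atoms: none
Why: Silylation of the allylic 3-hydroxyl is expected because the 4-hydroxyl, flanked by the 5-OTBS group and C3, is the least reactive hydroxyl of shikimates; the labile ether is not chromatographed.

Step 5
Reactants: 7 methyl 3-O-[(bromomethyl)dimethylsilyl]-5-O-TBS shikimate
Product: 8 cis-fused siloxane (five-membered ring O8–SiMe2–C1 across C8/C8a; methyl ester on C4a; 7-OH free; 6-OTBS; C1, O8, O7 and the ester on one face, O6 on the other)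
Conditions: Bu3SnH (1.3 equiv, syringe pump), AIBN (cat.), benzene (0.01 M), 80 °C
Reagents that add atoms: none
Why: A tin radical abstracts bromine from Si–CH2Br, the nucleophilic α-silyl methyl radical adds to C8a, the β-carbon of the enoate, and the resulting α-ester radical at C4a takes hydrogen from Bu3SnH, which carries the chain. The closest known reaction type is the silicon-tethered radical cyclisation of (bromomethyl)dimethylsilyl ethers of cyclic allylic alcohols, which is normally followed by Tamao–Fleming oxidation. The one ring closed is the 1-oxa-2-silacyclopentane, formed in the 5-exo-trig mode, and a five-membered ring across C8–C8a can only be cis-fused. C8a is therefore set by the tether: C1 is delivered to the face of O8, which turns the shikimate C3 carbinol into the C8/C8a relationship of 28. C4a is set by hydrogen transfer to the face anti to the new C1 (ester cis to C1) and is erased in step 13. The step needs 5-exo over 6-endo closure, which the polarity match (nucleophilic radical, electron-poor β-carbon) and ring-size kinetics both favour. It also needs ring closure to outrun reduction of the open radical, which slow addition of the stannane at high dilution secures. The free 7-hydroxyl, the TBS ether and the ester are inert to tin radicals.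

Step 6
Reactants: 8 cis-fused siloxane
Product: 10 lactone diol (cis-fused γ-lactone C4(=O)–O2–C1; 7,8-cis-diol; 6-OTBS), via triol ester 9 (not isolated)
Conditions: 30% H2O2, KF, KHCO3, THF/MeOH (1:1), rt; then CSA (cat.), CH2Cl2, rt
Reagents that add atoms: hydrogen peroxide, OO
Why: Tamao–Fleming oxidation turns the C1–Si bond into C1–OH and frees O8; the primary hydroxyl then closes the γ-lactone on the cis ester, and a trace of acid completes this. The lactone masks C1–OH and C4 together, and a bridged lactone through O8, should it form, is reduced in step 7 to a lactol that opens to the same hydroxy aldehyde in step 8.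

Step 7
Reactants: 10 lactone diol
Product: 11 lactol (7,8-diol; 6-OTBS)
Conditions: iBu2AlH (3.3 equiv), CH2Cl2, −78 °C; aq. potassium sodium tartrate
Reagents that add atoms: none
Why: Partial reduction of a γ-lactone stops at the lactol because the tetrahedral aluminate is stable at −78 °C; two equivalents of hydride are consumed by the free hydroxyls.

Step 8
Reactants: 11 lactol
Product: 12 alkyne triol (ethynyl on C4a; 1-OH, 7-OH, 8-OH; 6-OTBS)
Conditions: dimethyl (1-diazo-2-oxopropyl)phosphonate, K2CO3, MeOH, 0 °C → rt
Reagents that add atoms: dimethyl (1-diazo-2-oxopropyl)phosphonate, CC(=O)C(=[N+]=[N-])P(=O)(OC)OC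
Why: Seyferth–Gilbert homologation in the Ohira–Bestmann variant acts on the open hydroxy aldehyde form of the lactol: the diazomethylphosphonate anion adds, the diazoalkene loses nitrogen and a 1,2-hydrogen shift of the alkylidene carbene gives the terminal alkyne (C3). The ring opening also releases C1–OH.

Step 9
Reactants: 12 alkyne triol
Product: 13 1,8-O-(4-methoxybenzylidene) acetal (cis-fused 1,3-dioxane, aryl equatorial; 7-OH free; 6-OTBS)
Conditions: 4-MeOC6H4CH(OMe)2, CSA (cat.), CH2Cl2, rt
Reagents that add atoms: 4-methoxybenzaldehyde dimethyl acetal, COC(OC)c1ccc(OC)cc1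
Why: Under equilibrium an arylidene acetal prefers the six-membered 1,3-dioxane across the primary O1 and the axial O8 over a dioxolane on the 7,8-cis-diol, as in the 4,6-O-benzylidenation of galactosides; the acetal carbon settles with the aryl group equatorial and only the 7-hydroxyl stays free.

Step 10
Reactants: 13 1,8-O-(4-methoxybenzylidene) acetal
Product: 14 7-ketone
Conditions: Dess–Martin periodinane, NaHCO3, CH2Cl2, 0 °C → rt
Reagents that add atoms: none
Why: Dess–Martin oxidation of the only free hydroxyl under buffered conditions that do not epimerise C6 or C8; alkyne, acetal and silyl ether are inert.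

Step 11
Reactants: 14 7-ketone
Product: 15 7-methyl carbinol (7-OH cis to O8, methyl on the opposite face; C7 as in 28)
Conditions: MeMgBr (3 equiv), THF, −78 °C
Reagents that add atoms: methylmagnesium bromide, C[Mg]Br
Why: In this Grignard 1,2-addition the C8–O bond is axial in the cis-fused bicycle and the dioxane ring covers that face, so methyl should enter axially, anti to C8–O on the convex face, which places the new hydroxyl cis to O8. The equatorial 6-OTBS group lies near the carbonyl plane, and the excess reagent allows for deprotonation of the alkyne.

Step 12
Reactants: 15 7-methyl carbinol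
Product: 16 6,7-diol (secondary 6-OH, tertiary 7-OH)
Conditions: Bu4NF, THF, 0 °C → rt
Reagents that add atoms: none
Why: Fluoride cleaves the secondary TBS ether; the arylidene acetal, the tertiary alcohol and the terminal alkyne do not react.

Step 13
Reactants: 16 6,7-diol
Product: 18 ynenone (C4a=C5–C6=O; ethynyl on C4a; 7-OH free; acetal intact), via 6-ketone 17 (not isolated)
Conditions: IBX (3.5 equiv), 4-methoxypyridine N-oxide, DMSO, 25 → 40 °C
Reagents that add atoms: none
Why: IBX oxidises the secondary alcohol of a secondary/tertiary diol to the α-ketol without glycol cleavage and then dehydrogenates the ketone through its enol (IBX dehydrogenation). C7 is quaternary, so only C5 can enolise and the double bond can form only between C5 and C4a; the N-oxide ligand allows this near room temperature, which spares the acetal.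

Step 14
Reactants: 19 ethyl (S)-3-hydroxybutanoate
Product: 20 ethyl (2S,3S)-3-hydroxy-2-methylbutanoate
Conditions: LiN(iPr)2 (2.2 equiv), THF, −78 → −20 °C; MeI, DMPU, −78 → 0 °C
Reagents that add atoms: iodomethane, CI
Why: Fráter–Seebach alkylation: the chelated lithium alkoxide enolate is methylated on the face away from the C3 methyl, which sets the anti (2S) centre, the future C5'.

Step 15
Reactants: 20 ethyl (2S,3S)-3-hydroxy-2-methylbutanoate
Product: 21 ethyl (2S,3S)-3-(TBS-oxy)-2-methylbutanoate
Conditions: TBSCl, imidazole, DMF, rt
Reagents that add atoms: tert-butyldimethylsilyl chloride, CC(C)(C)[Si](C)(C)Cl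
Why: Standard silylation; the ether prevents retro-aldol and elimination in the following steps and is removed with the acetal in step 20.

Step 16
Reactants: 21 ethyl (2S,3S)-3-(TBS-oxy)-2-methylbutanoate
Product: 22 (2S,3S)-3-(TBS-oxy)-2-methylbutanal
Conditions: iBu2AlH (1.1 equiv), CH2Cl2, −78 °C
Reagents that add atoms: none
Why: Partial reduction of the ester through the cold-stable aluminium hemiacetal; the aldehyde is used at once to avoid epimerisation of its α-centre.

Step 17
Reactants: 22 (2S,3S)-3-(TBS-oxy)-2-methylbutanal
Product: 23 (2E,4R,5S)-5-(TBS-oxy)-2,4-dimethylhex-2-enal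
Conditions: Ph3P=C(CH3)CHO, toluene, 90 °C
Reagents that add atoms: 2-(triphenylphosphoranylidene)propanal, CC(C=O)=P(c1ccccc1)(c1ccccc1)c1ccccc1
Why: Wittig olefination with a stabilised formyl ylide gives the (E)-trisubstituted enal; the neutral conditions leave the α-stereocentre untouched.

Step 18
Reactants: 23 (2E,4R,5S)-5-(TBS-oxy)-2,4-dimethylhex-2-enal
Product: 24 (1E,3E,5R,6S)-6-(TBS-oxy)-1-iodo-3,5-dimethylhepta-1,3-diene
Conditions: CrCl2, CHI3, THF, 0 °C → rt
Reagents that add atoms: iodoform, IC(I)I
Why: Takai olefination: the geminal dichromium species formed from iodoform and divalent chromium adds to the aldehyde and eliminates to the (E)-vinyl iodide.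

Step 19
Reactants: 18 ynenone; 24 (1E,3E,5R,6S)-6-(TBS-oxy)-1-iodo-3,5-dimethylhepta-1,3-diene
Product: 25 protected dienynone (C3–C1' bond formed; acetal and side-chain TBS ether intact)
Conditions: Pd(PPh3)4 (5 mol%), CuI (10 mol%), Et3N, THF, rt
Reagents that add atoms: none
Why: Sonogashira coupling: zerovalent palladium inserts into the C–I bond with retention of geometry, the monovalent copper acetylide transmetalates and reductive elimination forms the C3–C1' bond. A tertiary amine is used so that no amine adds to the ynenone.

Step 20
Reactants: 25 protected dienynone
Product: 26 tetraol dienynone (1-OH, 7-OH, 8-OH and 6'-OH free)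
Conditions: CSA (cat.), MeOH, 0 °C → rt
Reagents that add atoms: none
Why: Acid-catalysed transacetalisation removes the 4-methoxybenzylidene group and methanolysis removes the secondary TBS ether; the tertiary alcohol, being α to the ketone, does not ionise. Early closure of the pyran under these conditions would be harmless.

Step 21
Reactants: 26 tetraol dienynone
Product: 27 deschloro compound (pyran ring closed, O2–C3 bond)
Conditions: Ph3PAuNTf2 (5 mol%), THF/CH2Cl2, rt
Reagents that add atoms: none
Why: Monovalent gold catalyses a 6-endo-dig hydroalkoxylation of the alkynol, the reaction type used to close isochromenes from 2-alkynylbenzyl alcohols. The π-complex is polarised so that C3, stabilised by the dienyl group, takes the C1 oxygen, while C4, next to the electron-poor C4a, takes the proton, giving the conjugated vinylogous ester. No stereocentre is formed.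

Step 22
Reactants: 27 deschloro compound
Product: 28 target, (7R,8R,8aS)-5-chloro-7,8-dihydroxy-3-[(1E,3E,5R,6S)-6-hydroxy-3,5-dimethylhepta-1,3-dien-1-yl]-7-methyl-8,8a-dihydro-1H-isochromen-6(7H)-one
Conditions: NCS (1.05 equiv), MeCN, 0 °C
Reagents that add atoms: N-chlorosuccinimide, O=C1CCC(=O)N1Cl
Why: Electrophilic α-halogenation of a vinylogous ester: attack at C5 gives a cation delocalised over C4a, C3 and O2, and loss of H-5 restores the whole chromophore, as in the C5 halogenation of related isochromenone vinylogous esters. The chain diene is cross-conjugated to O2 and part of the electron-poor polyene, so it is not activated.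

## Compound list

1 | shikimic acid, (3R,4S,5R)-3,4,5-trihydroxycyclohex-1-ene-1-carboxylic acid | OC(=O)C1=C[C@@H](O)[C@@H](O)[C@H](O)C1 | starting material
2 | methyl shikimate (not isolated) | COC(=O)C1=C[C@@H](O)[C@@H](O)[C@H](O)C1 | intermediate
3 | methyl 3,4-O-isopropylidene shikimate | COC(=O)C1=C[C@@H]2[C@@H](OC(C)(C)O2)[C@H](O)C1 | intermediate
4 | methyl 5-O-TBS-3,4-O-isopropylidene shikimate | COC(=O)C1=C[C@@H]2[C@@H](OC(C)(C)O2)[C@H](O[Si](C)(C)C(C)(C)C)C1 | intermediate
5 | methyl 5-O-TBS shikimate | COC(=O)C1=C[C@@H](O)[C@@H](O)[C@H](O[Si](C)(C)C(C)(C)C)C1 | intermediate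
6 | (bromomethyl)chlorodimethylsilane | C[Si](C)(Cl)CBr | starting material
7 | methyl 3-O-[(bromomethyl)dimethylsilyl]-5-O-TBS shikimate | COC(=O)C1=C[C@@H](O[Si](C)(C)CBr)[C@@H](O)[C@H](O[Si](C)(C)C(C)(C)C)C1 | intermediate
8 | cis-fused siloxane (O8–SiMe2–C1 ring; ester on C4a; 7-OH; 6-OTBS) | COC(=O)[C@@H]1C[C@@H](O[Si](C)(C)C(C)(C)C)[C@H](O)[C@@H]2O[Si](C)(C)C[C@H]12 | intermediate
9 | triol ester (1-OH, 7-OH, 8-OH; methyl ester on C4a; 6-OTBS; not isolated) | COC(=O)[C@@H]1C[C@@H](O[Si](C)(C)C(C)(C)C)[C@H](O)[C@H](O)[C@@H]1CO | intermediate
10 | lactone diol (cis-fused γ-lactone C4(=O)–O2–C1; 7,8-cis-diol; 6-OTBS) | O=C1OC[C@H]2[C@@H](O)[C@@H](O)[C@H](O[Si](C)(C)C(C)(C)C)C[C@@H]12 | intermediate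
11 | lactol (anomeric mixture; 7,8-diol; 6-OTBS) | OC1OC[C@H]2[C@@H](O)[C@@H](O)[C@H](O[Si](C)(C)C(C)(C)C)C[C@@H]12 | intermediate
12 | alkyne triol (ethynyl on C4a; 1-OH, 7-OH, 8-OH; 6-OTBS) | C#C[C@@H]1C[C@@H](O[Si](C)(C)C(C)(C)C)[C@H](O)[C@H](O)[C@@H]1CO | intermediate
13 | 1,8-O-(4-methoxybenzylidene) acetal (7-OH free; 6-OTBS) | C#C[C@@H]1C[C@@H](O[Si](C)(C)C(C)(C)C)[C@H](O)[C@@H]2O[C@H](c3ccc(OC)cc3)OC[C@H]12 | intermediate
14 | 7-ketone | C#C[C@@H]1C[C@@H](O[Si](C)(C)C(C)(C)C)C(=O)[C@@H]2O[C@H](c3ccc(OC)cc3)OC[C@H]12 | intermediate
15 | 7-methyl carbinol (7-OH cis to O8) | C#C[C@@H]1C[C@@H](O[Si](C)(C)C(C)(C)C)[C@](C)(O)[C@@H]2O[C@H](c3ccc(OC)cc3)OC[C@H]12 | intermediate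
16 | 6,7-diol | C#C[C@@H]1C[C@@H](O)[C@](C)(O)[C@@H]2O[C@H](c3ccc(OC)cc3)OC[C@H]12 | intermediate
17 | 6-ketone (not isolated) | C#C[C@@H]1CC(=O)[C@](C)(O)[C@@H]2O[C@H](c3ccc(OC)cc3)OC[C@H]12 | intermediate
18 | ynenone (C4a=C5–C6=O; ethynyl on C4a) | C#CC1=CC(=O)[C@](C)(O)[C@@H]2O[C@H](c3ccc(OC)cc3)OC[C@H]12 | intermediate
19 | ethyl (S)-3-hydroxybutanoate | CCOC(=O)C[C@H](C)O | starting material
20 | ethyl (2S,3S)-3-hydroxy-2-methylbutanoate | CCOC(=O)[C@@H](C)[C@H](C)O | intermediate
21 | ethyl (2S,3S)-3-(TBS-oxy)-2-methylbutanoate | CCOC(=O)[C@@H](C)[C@H](C)O[Si](C)(C)C(C)(C)C | intermediate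
22 | (2S,3S)-3-(TBS-oxy)-2-methylbutanal | O=C[C@@H](C)[C@H](C)O[Si](C)(C)C(C)(C)C | intermediate
23 | (2E,4R,5S)-5-(TBS-oxy)-2,4-dimethylhex-2-enal | O=C/C(C)=C/[C@@H](C)[C@H](C)O[Si](C)(C)C(C)(C)C | intermediate
24 | (1E,3E,5R,6S)-6-(TBS-oxy)-1-iodo-3,5-dimethylhepta-1,3-diene | I/C=C/C(C)=C/[C@@H](C)[C@H](C)O[Si](C)(C)C(C)(C)C | intermediate
25 | protected dienynone | CC(/C=C/C#CC1=CC(=O)[C@](C)(O)[C@@H]2O[C@H](c3ccc(OC)cc3)OC[C@H]12)=C\[C@@H](C)[C@H](C)O[Si](C)(C)C(C)(C)C | intermediate
26 | tetraol dienynone | CC(/C=C/C#CC1=CC(=O)[C@](C)(O)[C@H](O)[C@@H]1CO)=C\[C@@H](C)[C@H](C)O | intermediate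
27 | deschloro compound | CC(/C=C/C1=CC2=CC(=O)[C@](C)(O)[C@H](O)[C@@H]2CO1)=C\[C@@H](C)[C@H](C)O | intermediate
28 | CNP0536300.1 | CC(/C=C/C1=CC2=C(Cl)C(=O)[C@](C)(O)[C@H](O)[C@@H]2CO1)=C\[C@@H](C)[C@H](C)O | target

## Step count and risk

Total: 22 steps. Longest linear sequence: 17 steps from shikimic acid (steps 1 to 13 and 19 to 22). The side chain takes 5 steps (14 to 18) from ethyl (S)-3-hydroxybutanoate.

**Step 5 (key step).** The most likely failure is loss of the tether before ring closure. The free 7-hydroxyl next to the labile silyl ether can take over the silicon or displace bromide during the long hot addition, and the open radical can be reduced before it cyclises. An imperfect regiochemistry of silylation in step 4 would add to this. The fallback removes the free hydroxyl and the need for selective silylation. It sets out from 5, which is silylated on both hydroxyls with an excess of 6 to give the 3,4-bis[(bromomethyl)dimethylsilyl] ether F1. Under the conditions of step 5 with two equivalents of stannane, one tether closes onto C8a and the other radical is reduced, giving the 7-O-trimethylsilyl siloxane F2. Either tether can deliver C1 only to the face of O8. The conditions of step 6 cleave both silicon groups, and the fallback returns to the route at 10.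

**Step 11.** The risk is poor facial selectivity. Addition could proceed through the conformer with an axial 6-OTBS group, or through a magnesium chelate with O8, and put methyl on the face of O8. The fallback reverses the polarity so that the same accessible face gives the right carbinol. It sets out from 14, which is methylenated with Ph3P=CH2 (from Ph3PCH3Br and KOC(CH3)3) to the 7-methylene compound F3. Epoxidation with 3-chloroperoxybenzoic acid, from the face that the Grignard reagent had preferred, gives the spiro-epoxide F4 with its oxygen cis to O8. LiEt3BH opens F4 at the methylene carbon, and the fallback returns at 15.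

**Step 13.** The dehydrogenation may stall at the ketone, or go on to a second unsaturation towards C8a–C8 with loss of the C8a centre, and the acidic oxidant may open the acetal. The fallback replaces the one-pot oxidation by a selenium-based sequence. It sets out from 16, which is oxidised with Dess–Martin periodinane to the isolated ketone 17. Me3SiOTf and Et3N give the bis(trimethylsilyl) enol ether F5, PhSeCl at −78 °C gives the 5-phenylselenyl ketone F6, and oxidation with H2O2 followed by syn-elimination of the selenoxide and a mildly acidic work-up returns the route at 18. The selenium sits on C5 and the only β-hydrogen is H-4a, so the position of the double bond is again fixed.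

**Step 21.** The closure may go 5-exo onto C4, or the π-acid may engage the polyene. The fallback turns the alkyne into an alkene before the oxygen attacks. It sets out from 26: diethylamine adds to C3 of the ynenone in the 1,6-sense to give the 3-(diethylamino) dienone F7. Mild acid (pyridinium p-toluenesulfonate) then lets the C1 hydroxyl replace the amine by addition and elimination in a 6-endo-trig closure, and the fallback returns at 27.

**Step 22.** Chlorination may occur at C4 or on the chain, or twice. The fallback places the chlorine while only C5 can react. It sets out from 16 and goes through 17 and the bis(trimethylsilyl) enol ether F5 as in the fallback for step 13. N-Chlorosuccinimide then converts the enol ether into the 5-chloro ketone F8, LiN(SiMe3)2 and PhSeCl give the 5-chloro-5-phenylselenyl ketone F9, and oxidation with H2O2 followed by selenoxide elimination gives the 5-chloro ynenone F10. The conditions of steps 19 and 20 then give the protected 5-chloro dienynone F11 and the 5-chloro tetraol dienynone F12, and gold-catalysed closure as in step 21 brings the fallback back to the route at 28.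

## Further compounds

F1 | step 5 | methyl 3,4-bis-O-[(bromomethyl)dimethylsilyl]-5-O-TBS shikimate | COC(=O)C1=C[C@@H](O[Si](C)(C)CBr)[C@@H](O[Si](C)(C)CBr)[C@H](O[Si](C)(C)C(C)(C)C)C1
F2 | step 5 | 7-O-trimethylsilyl siloxane (O8–SiMe2–C1 ring; ester on C4a; 6-OTBS) | COC(=O)[C@@H]1C[C@@H](O[Si](C)(C)C(C)(C)C)[C@H](O[Si](C)(C)C)[C@@H]2O[Si](C)(C)C[C@H]12
F3 | step 11 | 7-methylene compound | C#C[C@@H]1C[C@@H](O[Si](C)(C)C(C)(C)C)C(=C)[C@@H]2O[C@H](c3ccc(OC)cc3)OC[C@H]12
F4 | step 11 | 7-spiro-epoxide (oxygen cis to O8) | C#C[C@@H]1C[C@@H](O[Si](C)(C)C(C)(C)C)[C@@]3(CO3)[C@@H]2O[C@H](c4ccc(OC)cc4)OC[C@H]12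
F5 | step 13 | bis(trimethylsilyl) enol ether of 17 | C#C[C@@H]1C=C(O[Si](C)(C)C)[C@](C)(O[Si](C)(C)C)[C@@H]2O[C@H](c3ccc(OC)cc3)OC[C@H]12
F6 | step 13 | 5-phenylselenyl ketone (7-O-trimethylsilyl) | C#C[C@@H]1C([Se]c3ccccc3)C(=O)[C@](C)(O[Si](C)(C)C)[C@@H]2O[C@H](c4ccc(OC)cc4)OC[C@H]12
F7 | step 21 | 3-(diethylamino) dienone | CC(/C=C/C(=CC1=CC(=O)[C@](C)(O)[C@H](O)[C@@H]1CO)N(CC)CC)=C\[C@@H](C)[C@H](C)O
F8 | step 22 | 5-chloro ketone (7-O-trimethylsilyl) | C#C[C@@H]1C(Cl)C(=O)[C@](C)(O[Si](C)(C)C)[C@@H]2O[C@H](c3ccc(OC)cc3)OC[C@H]12
F9 | step 22 | 5-chloro-5-phenylselenyl ketone (7-O-trimethylsilyl) | C#C[C@@H]1C(Cl)([Se]c3ccccc3)C(=O)[C@](C)(O[Si](C)(C)C)[C@@H]2O[C@H](c4ccc(OC)cc4)OC[C@H]12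
F10 | step 22 | 5-chloro ynenone | C#CC1=C(Cl)C(=O)[C@](C)(O)[C@@H]2O[C@H](c3ccc(OC)cc3)OC[C@H]12
F11 | step 22 | protected 5-chloro dienynone | CC(/C=C/C#CC1=C(Cl)C(=O)[C@](C)(O)[C@@H]2O[C@H](c3ccc(OC)cc3)OC[C@H]12)=C\[C@@H](C)[C@H](C)O[Si](C)(C)C(C)(C)C
F12 | step 22 | 5-chloro tetraol dienynone | CC(/C=C/C#CC1=C(Cl)C(=O)[C@](C)(O)[C@H](O)[C@@H]1CO)=C\[C@@H](C)[C@H](C)O
A1 | alternative 1 | trimethylsilyl enol ether of the cyclopentanone-fused δ-lactone with 7,8-acetonide | O=C1CC2=C(O[Si](C)(C)C)[C@]3(C)OC(C)(C)O[C@@H]3[C@@H]2CO1
A2 | alternative 1 | 5-chloro-6-oxo isochroman-3-one with 7,8-acetonide | O=C1CC2=C(Cl)C(=O)[C@]3(C)OC(C)(C)O[C@@H]3[C@@H]2CO1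
A3 | alternative 2 | benzoic acid | OC(=O)c1ccccc1
A4 | alternative 2 | (1S,2R)-1,2-dihydroxycyclohexa-3,5-diene-1-carboxylic acid | OC(=O)[C@@]1(O)[C@H](O)C=CC=C1
A5 | alternative 3 | acyclic chloromethyl ketone ynone (7,8-acetonide, free C1 hydroxyl, silylated side chain) | ClCC(=O)[C@]1(C)OC(C)(C)O[C@@H]1[C@H](CO)C#CC(=O)/C=C/C(C)=C/[C@@H](C)[C@H](C)O[Si](C)(C)C(C)(C)C
A6 | alternative 3 | target protected as 7,8-acetonide and side-chain TBS ether | CC(/C=C/C1=CC2=C(Cl)C(=O)[C@]3(C)OC(C)(C)O[C@@H]3[C@@H]2CO1)=C\[C@@H](C)[C@H](C)O[Si](C)(C)C(C)(C)C
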